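Rings: flavone = A (benzo), C (pyranone), B (1,4-phenylene); flavanone = D (benzo), E (dihydropyranone), F (4-hydroxyphenyl). Doubly primed locants belong to rings D and E, triply primed ones to ring F.
The plan rests on ring A. Its oxygens on C5, C7 and C8a (O1) are 1,3,5-related and the carbonyl carbon C4 hangs on C4a between C5 and C8a. This is the pattern left when an oxygen nucleophile and an acyl group add across the triple bond of 3,5-dimethoxybenzyne.
Disconnections, backwards: three O-benzyl groups; C2''–C1''' (asymmetric aryl 1,4-addition to a 2-unsubstituted chromone); O1''–C2'' of ring E (enaminone closure); then O1–C8a, C4–C4a and O1–C2 of ring C (aryne plus arylpropiolic acid).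
The acid is cut at alkyne–ring B (Sonogashira), acetyl–ring D (Friedel–Crafts) and ring B–O (Ullmann), back to syringaldehyde, 1,4-diiodobenzene and propiolic acid; the aryne precursor comes from 3,5-dimethoxyphenol.
Ring order: A, B, D and F are bought, ring C closes in step 9 and ring E in step 10; C2'' is set in step 13, after every acidic, basic or Lewis-acidic operation.

Key step: step 9

Assumption: the (S) antipode of the biaryl diphosphine in step 13 is taken to give (2''S), by analogy with its known sense on 2-cyclohexenone (the CIP descriptor carries over unchanged from 3-arylcyclohexanone to flavanone). The configuration of 27 is to be checked by circular dichroism, and the (R) ligand is equally available.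

Step 1
Reactants: 1 3,5-dimethoxyphenol
Product: 2 3,5-dimethoxyphenyl N-isopropylcarbamate
Conditions: i-PrNCO, Et3N (cat.), CH2Cl2, rt
Reagents that add atoms: isopropyl isocyanate, CC(C)N=C=O
Why: Base-catalysed addition of the phenol O–H across the isocyanate (carbamoylation) installs a secondary O-aryl carbamate, the strongest ortho director this ring can carry and one that can later be removed without strong base.

Step 2
Reactants: 2 3,5-dimethoxyphenyl N-isopropylcarbamate
Product: 6 3,5-dimethoxy-2-(trimethylsilyl)phenyl N-isopropylcarbamate, via N-TBS carbamate 3 (not isolated), via aryllithium 4 (not isolated), via C-silylated N-TBS carbamate 5 (not isolated)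
Conditions: TBSOTf, TMEDA, Et2O, 0 °C to rt; n-BuLi, TMEDA, −78 °C; TMSCl, −78 °C to rt; aq NaHSO4
Reagents that add atoms: chlorotrimethylsilane, C[Si](C)(C)Cl; TBSOTf, CC(C)(C)[Si](C)(C)OS(=O)(=O)C(F)(F)F (its silyl group is carried only by 3, 4, 5); n-butyllithium, [Li]CCCC (its lithium is carried only by 4)
Why: Directed ortho-metalation, in which N-silylation masks the N–H and the carbamate together with the C3 methoxy group steers n-BuLi to C2 (equivalent to C6) rather than to C4, which has only the two weaker methoxy directors; at −78 °C TMSCl should trap the aryllithium before an anionic ortho-Fries shift, and the acidic work-up removes the N-silyl group.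

Step 3
Reactants: 6 3,5-dimethoxy-2-(trimethylsilyl)phenyl N-isopropylcarbamate
Product: 8 3,5-dimethoxy-2-(trimethylsilyl)phenyl trifluoromethanesulfonate, via silylphenol 7 (not isolated)
Conditions: Et2NH, DBU, MeCN, 40 °C; then PhNTf2, rt
Reagents that add atoms: N-phenylbis(trifluoromethanesulfonimide), O=S(=O)(N(c1ccccc1)S(=O)(=O)C(F)(F)F)C(F)(F)F
Why: E1cB cleavage of the secondary carbamate (DBU takes the N–H, the aryloxide leaves, Et2NH traps the isocyanate) frees the protodesilylation-prone silylphenoxide, which is O-triflated in the same flask so that it never has to be handled.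

Step 4
Reactants: 9 syringaldehyde; 10 1,4-diiodobenzene
Product: 11 4-(4-iodophenoxy)-3,5-dimethoxybenzaldehyde
Conditions: 10 (3 equiv), CuI (10 mol%), picolinic acid (20 mol%), K3PO4, DMSO, 90 °C
Reagents that add atoms: none
Why: Ullmann diaryl ether coupling on monovalent copper with picolinic acid, a ligand suited to di-ortho-substituted phenols; the excess of symmetrical diiodide holds back double coupling, the first aryloxy group makes the remaining C–I bond more electron-rich and slower, and the non-enolisable aldehyde tolerates K3PO4.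

Step 5
Reactants: 11 4-(4-iodophenoxy)-3,5-dimethoxybenzaldehyde
Product: 13 4-(4-iodophenoxy)-3,5-dimethoxyphenol, via aryl formate 12 (not isolated)
Conditions: 30% H2O2, H2SO4 (cat.), MeOH, rt
Reagents that add atoms: hydrogen peroxide, OO
Why: Acid-mediated Dakin-type (Baeyer–Villiger) oxidation, chosen because the alkaline Dakin reaction needs a free ortho or para hydroxyl that 11 lacks; in acidic methanol the H2O2 perhemiacetal rearranges by migration of the aryl group, helped by its para aryloxy oxygen, the formate is methanolysed in situ, and no peracid is present that could oxidise the aryl iodide.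

Step 6
Reactants: 13 4-(4-iodophenoxy)-3,5-dimethoxyphenol
Product: 14 1-[6-hydroxy-3-(4-iodophenoxy)-2,4-dimethoxyphenyl]ethan-1-one
Conditions: AcOH, BF3·OEt2, 70 °C; then H2O, aq NaOAc
Reagents that add atoms: acetic acid, CC(=O)O
Why: Friedel–Crafts acylation (by way of the O-acetate and a Fries shift) at one of the two symmetry-equivalent carbons ortho to the phenol of the trioxygenated ring D, the iodophenoxy ring being far less activated; the product is held as its BF2 chelate, which stops a second acylation, and is freed in the aqueous work-up.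

Step 7
Reactants: 14 1-[6-hydroxy-3-(4-iodophenoxy)-2,4-dimethoxyphenyl]ethan-1-one
Product: 15 1-[3-(4-iodophenoxy)-2,4-dimethoxy-6-(methoxymethoxy)phenyl]ethan-1-one
Conditions: MOMCl, i-Pr2NEt, CH2Cl2, 0 °C to reflux
Reagents that add atoms: chloromethyl methyl ether, COCCl
Why: Williamson-type O-alkylation of the chelated phenol by the very reactive MOMCl gives an acetal that withstands DBU, fluoride and 125 °C, and it hides the only O–H that the aryne would otherwise arylate.

Step 8
Reactants: 15 1-[3-(4-iodophenoxy)-2,4-dimethoxy-6-(methoxymethoxy)phenyl]ethan-1-one; 16 propiolic acid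
Product: 17 3-{4-[3-acetyl-2,6-dimethoxy-4-(methoxymethoxy)phenoxy]phenyl}prop-2-ynoic acid
Conditions: 16 (1.5 equiv), Pd(PPh3)2Cl2 (5 mol%), dppb (10 mol%), DBU (3 equiv), DMSO, rt; cold aq citric acid
Reagents that add atoms: none
Why: Copper-free Sonogashira coupling of propiolic acid as its DBU salt, in which an aryl iodide rather than a bromide lets oxidative addition to zerovalent palladium run at room temperature, below the range where arylpropiolates lose CO2 and couple a second time; leaving out copper avoids Glaser coupling and copper-promoted decarboxylation.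

Step 9
Reactants: 17 3-{4-[3-acetyl-2,6-dimethoxy-4-(methoxymethoxy)phenoxy]phenyl}prop-2-ynoic acid; 8 3,5-dimethoxy-2-(trimethylsilyl)phenyl trifluoromethanesulfonate
Product: 20 2-{4-[3-acetyl-2,6-dimethoxy-4-(methoxymethoxy)phenoxy]phenyl}-5,7-dimethoxy-4H-chromen-4-one, via 3,5-dimethoxybenzyne 18 (not isolated), via o-hydroxyaryl ynone 19 (not isolated)
Conditions: 8 (1.5 equiv), CsF (4 equiv), THF, 125 °C, sealed tube
Reagents that add atoms: none
Why: Fluoride removes the silyl group of 8 and triflate departs to give aryne 18, which the cesium carboxylate of 17 attacks at the aryne carbon remote from the neighbouring methoxy group, because the charge then builds up on the carbon beside that inductively withdrawing oxygen (O1–C8a). This aryl anion attacks its own ester carbonyl through a strained four-membered alkoxide that collapses to the o-acylphenoxide of ynone 19 (C4–C4a), so the aryne has in effect entered the acyl C–O bond of the acid. Ring C is shut when this phenoxide oxygen adds to the β-carbon of the ynone in 6-endo-dig fashion (oxa-Michael, O1–C2), and the allenolate takes back the proton parked on fluoride at the outset. The closest known reaction type is the fluoride-induced insertion of arynes into the C–O bond of carboxylic acids to give o-hydroxyaryl ketones, which with 3-arylpropiolic acids is known to run on to flavones. No stereocentre is formed; the step needs regioselective addition to the aryne, secured by the C3 methoxy group of 18 (oxygens end up on C5, C7 and C8a), and acyl transfer ahead of protonation of the aryl anion, favoured by hot THF in which CsF is sparingly soluble and proton sources are scarce. In 17 the MOM ether keeps the only phenol away from the aryne, and the acetyl group, twisted between two ortho oxygens and lacking β-dicarbonyl acidity, should stay a spectator.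

Step 10
Reactants: 20 2-{4-[3-acetyl-2,6-dimethoxy-4-(methoxymethoxy)phenoxy]phenyl}-5,7-dimethoxy-4H-chromen-4-one
Product: 23 2-{4-[(5,7-dimethoxy-4-oxo-4H-chromen-6-yl)oxy]phenyl}-5,7-dimethoxy-4H-chromen-4-one, via MOM-protected enaminone 21 (not isolated), via phenolic enaminone 22 (not isolated)
Conditions: DMF-DMA, 110 °C; evaporate; conc. HCl, MeOH–CH2Cl2, 40 °C
Reagents that add atoms: N,N-dimethylformamide dimethyl acetal, COC(OC)N(C)C
Why: Enaminone chromone synthesis, in which the acetal condenses with the only C–H acidic methyl group while the MOM ether shields the phenol from O-methylation by the reagent; HCl then removes the MOM group and the freed phenol closes ring E by 6-endo-trig addition–elimination with loss of dimethylamine, so O1'' is locked in a ring before the other ortho oxygen is unmasked.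

Step 11
Reactants: 23 2-{4-[(5,7-dimethoxy-4-oxo-4H-chromen-6-yl)oxy]phenyl}-5,7-dimethoxy-4H-chromen-4-one
Product: 24 5-hydroxy-2-{4-[(5-hydroxy-7-methoxy-4-oxo-4H-chromen-6-yl)oxy]phenyl}-7-methoxy-4H-chromen-4-one
Conditions: BCl3 (5 equiv), CH2Cl2, −78 °C to rt; then MeOH, aq HCl
Reagents that add atoms: none
Why: Chelation-controlled ether cleavage, in which BCl3 ties each pyranone carbonyl to its peri methoxy oxygen in a six-membered chelate so that chloride removes only the C5 and C5'' methyl groups and both C7 methoxy groups and the diaryl ether stay; done on the achiral, ring-closed chromone, it avoids Lewis-acid opening of a flavanone at its 4-alkoxybenzylic C2''–O1'' bond and any confusion between two free ortho hydroxyls.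

Step 12
Reactants: 24 5-hydroxy-2-{4-[(5-hydroxy-7-methoxy-4-oxo-4H-chromen-6-yl)oxy]phenyl}-7-methoxy-4H-chromen-4-one
Product: 25 5-(benzyloxy)-2-{4-[(5-(benzyloxy)-7-methoxy-4-oxo-4H-chromen-6-yl)oxy]phenyl}-7-methoxy-4H-chromen-4-one
Conditions: BnBr (4 equiv), Cs2CO3 (4 equiv), n-Bu4NI (cat.), dry MeCN, 60 °C
Reagents that add atoms: benzyl bromide, BrCc1ccccc1
Why: Williamson benzylation under forcing but anhydrous conditions overcomes the hydrogen bond of both peri hydroxyls; the benzyl ethers keep the 5-hydroxy-4-oxo units from binding rhodium as acetylacetonate-like chelates in the next step and can leave at the end by neutral hydrogenolysis.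

Step 13
Reactants: 25 5-(benzyloxy)-2-{4-[(5-(benzyloxy)-7-methoxy-4-oxo-4H-chromen-6-yl)oxy]phenyl}-7-methoxy-4H-chromen-4-one; 26 4-(benzyloxy)phenylboronic acid
Product: 27 5-(benzyloxy)-2-{4-[((2S)-5-(benzyloxy)-2-[4-(benzyloxy)phenyl]-7-methoxy-4-oxo-2,3-dihydro-4H-chromen-6-yl)oxy]phenyl}-7-methoxy-4H-chromen-4-one
Conditions: 26 (3 equiv), [Rh(OH)(cod)]2 (2.5 mol%), (S)-MeO-F12-BIPHEP [(S)-6,6'-dimethoxybiphenyl-2,2'-diylbis(bis(3,4,5-trifluorophenyl)phosphine)] (5.5 mol%), toluene–H2O, rt
Reagents that add atoms: none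
Why: Hayashi–Miyaura asymmetric 1,4-addition, in which the arylrhodium formed by transmetalation inserts the C2''=C3'' bond of the 2-unsubstituted chromone and water hydrolyses the oxa-π-allyl rhodium, the C2-symmetric (S)-diphosphine leaving one enone face open so that C2'' should form as (S); the electron-poor ligand allows room temperature, where 1,2-addition and retro-oxa-Michael racemisation should not compete, and the flavone enone is inert because its β-carbon already bears ring B.

Step 14
Reactants: 27 5-(benzyloxy)-2-{4-[((2S)-5-(benzyloxy)-2-[4-(benzyloxy)phenyl]-7-methoxy-4-oxo-2,3-dihydro-4H-chromen-6-yl)oxy]phenyl}-7-methoxy-4H-chromen-4-one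
Product: 28 5-hydroxy-2-{4-[((2S)-5-hydroxy-2-(4-hydroxyphenyl)-7-methoxy-4-oxo-2,3-dihydro-4H-chromen-6-yl)oxy]phenyl}-7-methoxy-4H-chromen-4-one (CNP0202121.1)
Conditions: H2 (1 atm), 10% Pd/C, EtOAc–THF, rt; filtration and evaporation below 30 °C, no base
Reagents that add atoms: none
Why: Catalytic hydrogenolysis of the three benzyl aryl ethers is neutral, so the base- and Lewis-acid-labile C2'' centre is left alone; the reaction is stopped after uptake of three equivalents of H2, before the slower reduction of the flavone C2=C3 bond or cleavage of the cyclic benzylic C2''–O1'' bond.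

Compound list
1 | 3,5-dimethoxyphenol | COc1cc(O)cc(OC)c1 | starting material
2 | 3,5-dimethoxyphenyl N-isopropylcarbamate | COc1cc(OC)cc(OC(=O)NC(C)C)c1 | intermediate
3 | 3,5-dimethoxyphenyl N-(tert-butyldimethylsilyl)-N-isopropylcarbamate | COc1cc(OC)cc(OC(=O)N(C(C)C)[Si](C)(C)C(C)(C)C)c1 | intermediate
4 | 2-lithio-3,5-dimethoxyphenyl N-(tert-butyldimethylsilyl)-N-isopropylcarbamate | COc1cc(OC)c([Li])c(OC(=O)N(C(C)C)[Si](C)(C)C(C)(C)C)c1 | intermediate
5 | 3,5-dimethoxy-2-(trimethylsilyl)phenyl N-(tert-butyldimethylsilyl)-N-isopropylcarbamate | COc1cc(OC)c([Si](C)(C)C)c(OC(=O)N(C(C)C)[Si](C)(C)C(C)(C)C)c1 | intermediate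
6 | 3,5-dimethoxy-2-(trimethylsilyl)phenyl N-isopropylcarbamate | COc1cc(OC)c([Si](C)(C)C)c(OC(=O)NC(C)C)c1 | intermediate
7 | 3,5-dimethoxy-2-(trimethylsilyl)phenol | COc1cc(O)c([Si](C)(C)C)c(OC)c1 | intermediate
8 | 3,5-dimethoxy-2-(trimethylsilyl)phenyl trifluoromethanesulfonate | COc1cc(OC)c([Si](C)(C)C)c(OS(=O)(=O)C(F)(F)F)c1 | intermediate
9 | syringaldehyde | COc1cc(C=O)cc(OC)c1O | starting material
10 | 1,4-diiodobenzene | Ic1ccc(I)cc1 | starting material
11 | 4-(4-iodophenoxy)-3,5-dimethoxybenzaldehyde | COc1cc(C=O)cc(OC)c1Oc1ccc(I)cc1 | intermediate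
12 | 4-(4-iodophenoxy)-3,5-dimethoxyphenyl formate | COc1cc(OC=O)cc(OC)c1Oc1ccc(I)cc1 | intermediate
13 | 4-(4-iodophenoxy)-3,5-dimethoxyphenol | COc1cc(O)cc(OC)c1Oc1ccc(I)cc1 | intermediate
14 | 1-[6-hydroxy-3-(4-iodophenoxy)-2,4-dimethoxyphenyl]ethan-1-one | CC(=O)c1c(O)cc(OC)c(Oc2ccc(I)cc2)c1OC | intermediate
15 | 1-[3-(4-iodophenoxy)-2,4-dimethoxy-6-(methoxymethoxy)phenyl]ethan-1-one | CC(=O)c1c(OCOC)cc(OC)c(Oc2ccc(I)cc2)c1OC | intermediate
16 | propiolic acid | C#CC(=O)O | starting material
17 | 3-{4-[3-acetyl-2,6-dimethoxy-4-(methoxymethoxy)phenoxy]phenyl}prop-2-ynoic acid | OC(=O)C#Cc1ccc(Oc2c(OC)cc(OCOC)c(C(C)=O)c2OC)cc1 | intermediate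
18 | 3,5-dimethoxybenzyne | COC1=CC(OC)=CC#C1 | intermediate
19 | 1-(2-hydroxy-4,6-dimethoxyphenyl)-3-{4-[3-acetyl-2,6-dimethoxy-4-(methoxymethoxy)phenoxy]phenyl}prop-2-yn-1-one | COc1cc(O)c(C(=O)C#Cc2ccc(Oc3c(OC)cc(OCOC)c(C(C)=O)c3OC)cc2)c(OC)c1 | intermediate
20 | 2-{4-[3-acetyl-2,6-dimethoxy-4-(methoxymethoxy)phenoxy]phenyl}-5,7-dimethoxy-4H-chromen-4-one | COc1cc(OC)c2c(=O)cc(-c3ccc(Oc4c(OC)cc(OCOC)c(C(C)=O)c4OC)cc3)oc2c1 | intermediate
21 | 2-{4-[3-[(E)-3-(dimethylamino)prop-2-enoyl]-2,6-dimethoxy-4-(methoxymethoxy)phenoxy]phenyl}-5,7-dimethoxy-4H-chromen-4-one | COc1cc(OC)c2c(=O)cc(-c3ccc(Oc4c(OC)cc(OCOC)c(C(=O)/C=C/N(C)C)c4OC)cc3)oc2c1 | intermediate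
22 | 2-{4-[3-[(E)-3-(dimethylamino)prop-2-enoyl]-4-hydroxy-2,6-dimethoxyphenoxy]phenyl}-5,7-dimethoxy-4H-chromen-4-one | COc1cc(OC)c2c(=O)cc(-c3ccc(Oc4c(OC)cc(O)c(C(=O)/C=C/N(C)C)c4OC)cc3)oc2c1 | intermediate
23 | 2-{4-[(5,7-dimethoxy-4-oxo-4H-chromen-6-yl)oxy]phenyl}-5,7-dimethoxy-4H-chromen-4-one | COc1cc(OC)c2c(=O)cc(-c3ccc(Oc4c(OC)cc5occc(=O)c5c4OC)cc3)oc2c1 | intermediate
24 | 5-hydroxy-2-{4-[(5-hydroxy-7-methoxy-4-oxo-4H-chromen-6-yl)oxy]phenyl}-7-methoxy-4H-chromen-4-one | COc1cc(O)c2c(=O)cc(-c3ccc(Oc4c(OC)cc5occc(=O)c5c4O)cc3)oc2c1 | intermediate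
25 | 5-(benzyloxy)-2-{4-[(5-(benzyloxy)-7-methoxy-4-oxo-4H-chromen-6-yl)oxy]phenyl}-7-methoxy-4H-chromen-4-one | COc1cc(OCc6ccccc6)c2c(=O)cc(-c3ccc(Oc4c(OC)cc5occc(=O)c5c4OCc4ccccc4)cc3)oc2c1 | intermediate
26 | 4-(benzyloxy)phenylboronic acid | OB(O)c1ccc(OCc2ccccc2)cc1 | starting material
27 | 5-(benzyloxy)-2-{4-[((2S)-5-(benzyloxy)-2-[4-(benzyloxy)phenyl]-7-methoxy-4-oxo-2,3-dihydro-4H-chromen-6-yl)oxy]phenyl}-7-methoxy-4H-chromen-4-one | COc1cc(OCc6ccccc6)c2c(=O)cc(-c3ccc(Oc4c(OC)cc5c(c4OCc4ccccc4)C(=O)C[C@@H](c4ccc(OCc6ccccc6)cc4)O5)cc3)oc2c1 | intermediate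
28 | 5-hydroxy-2-{4-[((2S)-5-hydroxy-2-(4-hydroxyphenyl)-7-methoxy-4-oxo-2,3-dihydro-4H-chromen-6-yl)oxy]phenyl}-7-methoxy-4H-chromen-4-one (CNP0202121.1) | COc1cc(O)c2c(=O)cc(-c3ccc(Oc4c(OC)cc5c(c4O)C(=O)C[C@@H](c4ccc(O)cc4)O5)cc3)oc2c1 | target

Total step count: 14 (3 to the aryne precursor, 5 to the acid, 6 from their union to the target).
Longest linear sequence: 11 steps (steps 4 to 14, from syringaldehyde).

Steps most likely to fail

**Step 9 (key step).**
- What may go wrong:
  - protonation of the aryl anion before acyl transfer, which ends in plain O-arylation of the acid;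
  - thermal loss of CO2 from the propiolate at 125 °C;
  - conjugate attack of the aryl anion on the alkyne instead of the carbonyl;
  - capture of the intermediate phenoxide by a second aryne.
- Fallback: it sets out from 17 and 1 and comes back at 20.
  - The loss of CO2 is made deliberate (CuCl, Et3N, MeCN, 60 °C) to give the terminal alkyne 1-[3-(4-ethynylphenoxy)-2,4-dimethoxy-6-(methoxymethoxy)phenyl]ethan-1-one F1.
  - Compound 1 is iodinated with N-iodosuccinimide (MeCN, 0 °C) at the less crowded carbon ortho to the hydroxyl to give 2-iodo-3,5-dimethoxyphenol F2.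
  - F1, F2 and CO (1 atm) are joined by palladium-catalysed carbonylative Sonogashira annulation (PdCl2(dppf), Et2NH, 60 °C).
  - This passes through the same ynone 19, the secondary amine steers its closure to the six-membered ring, and 20 results.

**Step 13.**
- What may go wrong:
  - sluggish insertion of the electron-rich, 5,6,7-trioxygenated chromone, so that protodeboronation of the electron-rich boronic acid outruns addition;
  - erosion of the enantiomeric purity by reversible opening of ring E if heating becomes necessary.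
- Fallback: it sets out from 25 and comes back at 27, making the C–O bond rather than the C–C bond in the asymmetric event.
  - Dilute aqueous KOH in EtOH–THF at rt adds to C2'', which carries only hydrogen and is attacked much faster than the aryl-substituted C2 of the flavone. Loss of formate gives 2-{4-[3-acetyl-2-(benzyloxy)-4-hydroxy-6-methoxyphenoxy]phenyl}-5-(benzyloxy)-7-methoxy-4H-chromen-4-one F3, in which only the future O1'' is free.
  - Claisen–Schmidt condensation with 4-(benzyloxy)benzaldehyde (O=Cc1ccc(OCc2ccccc2)cc1; KOH, EtOH, rt) gives the 2'-hydroxychalcone 5-(benzyloxy)-2-{4-[2-(benzyloxy)-3-{(E)-3-[4-(benzyloxy)phenyl]prop-2-enoyl}-4-hydroxy-6-methoxyphenoxy]phenyl}-7-methoxy-4H-chromen-4-one F4.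
  - A bifunctional 9-amino(9-deoxy)-epi-cinchona 3,5-bis(trifluoromethyl)phenyl thiourea (toluene, 0 °C to rt) closes ring E by enantioselective 6-endo-trig oxa-Michael addition to 27. The pseudoenantiomer that gives the (S) series is chosen.

**Step 4.**
- What may go wrong:
  - slow C–O coupling, because the phenoxide is flanked by two methoxy groups and weakened by the para formyl group;
  - a second coupling on the diiodide;
  - reductive loss of iodine at 90 °C.
- Fallback: it sets out from 9 and comes back at 11.
  - The potassium phenoxide of 9 (t-BuOK, THF, rt to 40 °C) is arylated without metal by bis(4-bromophenyl)iodonium triflate (Brc1ccc([I+]c2ccc(Br)cc2)cc1.[O-]S(=O)(=O)C(F)(F)F). This ligand coupling at trivalent iodine is little affected by ortho substituents and gives 4-(4-bromophenoxy)-3,5-dimethoxybenzaldehyde F5.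
  - An aromatic Finkelstein exchange (CuI, NaI, trans-N,N'-dimethylcyclohexane-1,2-diamine, dioxane, 110 °C) then converts F5 into 11.

Further compounds
F1 | step 9 | 1-[3-(4-ethynylphenoxy)-2,4-dimethoxy-6-(methoxymethoxy)phenyl]ethan-1-one | C#Cc1ccc(Oc2c(OC)cc(OCOC)c(C(C)=O)c2OC)cc1
F2 | step 9 | 2-iodo-3,5-dimethoxyphenol | COc1cc(O)c(I)c(OC)c1
F3 | step 13 | 2-{4-[3-acetyl-2-(benzyloxy)-4-hydroxy-6-methoxyphenoxy]phenyl}-5-(benzyloxy)-7-methoxy-4H-chromen-4-one | COc1cc(OCc6ccccc6)c2c(=O)cc(-c3ccc(Oc4c(OC)cc(O)c(C(C)=O)c4OCc4ccccc4)cc3)oc2c1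
F4 | step 13 | 5-(benzyloxy)-2-{4-[2-(benzyloxy)-3-{(E)-3-[4-(benzyloxy)phenyl]prop-2-enoyl}-4-hydroxy-6-methoxyphenoxy]phenyl}-7-methoxy-4H-chromen-4-one | COc1cc(OCc5ccccc5)c2c(=O)cc(-c3ccc(Oc4c(OC)cc(O)c(C(=O)/C=C/c6ccc(OCc7ccccc7)cc6)c4OCc4ccccc4)cc3)oc2c1
F5 | step 4 | 4-(4-bromophenoxy)-3,5-dimethoxybenzaldehyde | COc1cc(C=O)cc(OC)c1Oc1ccc(Br)cc1
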